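Take the earliest readings of each run and ask what the rate per unit of charge does when the charge changes.

| run | time / s | E / % | D / % |
|---|---|---|---|
| autumn | 10.0 | 0 | 2.0 |
| autumn | 20.0 | 0.6 | 4.9 |
| autumn | 50.0 | 1.8 | 8.9 |
| spring | 10.0 | 0 | 2.9 |
| spring | 12.0 | 0.3 | 2.2 |
| spring | 25.0 | 0.3 | 4.9 |
| spring | 60.0 | 1.5 | 9.9 |

(scatter of a reading: 0.5 percentage points)

in all of them: J 18 mM (held)

| flask | G | remark | time |
|---|---|---|---|
| autumn | 0.050 M | the very flask that is asked about, followed so far |  |
| spring | 0.034 M | run made earlier |  |
| flask | 0.050 M |  | 2.5 min |

1. concentration of E at 2.5 min, in M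
2. concentration of D at 2.5 min, in M
3. concentration of Z at 2.5 min, in M
4. concentration of G at 2.5 min, in M

**First instants.** J starts out of solution, yet D reads 2.0% after 10.0 s in the autumn run, so I can read no lag beyond the scatter of 0.5 percentage points. I treat G as unchanged over these first seconds and take D plus E, over time, as the rate. I sum both over the early readings, up to 20.0 s in autumn and 25.0 s in spring:

autumn: 0.00250 /s

spring: 0.00226 /s

The charges stand in the ratio 1.47, but these readings stand in the ratio 1.11, which is near one given the scatter. So I read the first step as first order in G, and pseudo-first-order if J, held at 18 mM, takes part. I carry the mean of these two readings as k′, the charge rate, the fraction of the G present that leaves by this first step each second: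

k′ = 0.00238 /s

**Middle.** If this step were G's one exit, one minus exp(−k′t) would be the share made by time t. D plus E falls short of that by 0.51 points at 50.0 s in autumn and 1.9 points at 60.0 s in spring. That is a hint of a further sink, no more.

**End.** At 2.5 min my share is

S = 30.0%

which in this reckoning, with J held at 18 mM, does not depend on the charge. That puts G near 0.0350 M in this flask, and any second drain on G lowers it.

The forecast says 0.004 M of E, 0.007 M of D, 0.0023 M of Z and 0.0345 M of G, holding that “G is consumed first order”.

    G + L → D (k = 0.170 /M/s)
    D → E (k = 0.00550 /s)
    G + D → Z (k = 0.310 /M/s)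
    J ⇌ L, rate k4*(csat - [L]) (kL = 0.520 /s)

The flask at 2.5 min holds 0.0260 M of G, with 0.00366 M of E, 0.00584 M of D and 0.00725 M of Z. The net turnover of the step from G + L to D is 33.5% of the charge, against my S of 30.0%, while G has lost 48.0%. In the neighbour flask charged with 0.020 M of G, S stays 30.0% at the same time. There D, E and the one G in each Z that came through D add up to 34.9%.

The numbers in the tables were generated by integration for an exercise; noise was put on by code.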